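Target forms from substrate on a carrier that salt renews and impurity destroys, and I wanted to know how much of it stands at the asked time.

    fresh carrier + impurity → spent catalyst (k1 = 250 L mol⁻¹ s⁻¹)
    crystals ⇌ target, rate k2*(cs2 - [target]) while solid is left; crystals form when [target] > cs2 (cs2 = 0.058 M, k2 = 0.078 s⁻¹)
    substrate + fresh carrier → target + spent carrier (k3 = 220 L mol⁻¹ s⁻¹)
    spent carrier + salt in the second phase ⇌ fresh carrier + spent salt in the second phase (K4 = 0.72, k4 = 7.0 L mol⁻¹ s⁻¹)

substrate 0.10 M; salt in the second phase 0.200 M; spent carrier 1.3 mM; impurity 1.5 mM; time 2.5 min; volume of the second phase over the first 1.0

- target is meant together with its crystals
- in the second phase: salt in the second phase, spent salt in the second phase; everything else is in the first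
- charges count per volume of the first phase; a concentration in a rate is the amount of a species over the volume of its own phase; every rate counts per litre of the first phase
- solid, in amounts per volume of the solution: crystals
- run time (flask): 2.5 min

* how much target and crystals together there is at 2.5 min, in percent of the substrate charged
* the change that raises the amount of target and crystals together at 2.5 min, in percent of the substrate charged most ("none" if none brings more than 2 percentage points) (Sunday's / Monday's / Wednesday's / none)
* amount of target and crystals together at 2.5 min, in percent of the substrate charged, after Monday's

I wrote a for the fraction of substrate left and b for the fraction of impurity left, and I went up the time scales from the fastest. At the start, fresh carrier met substrate with a half-life of 0.0315 s, while salt renewed spent carrier with a half-life of 0.495 s. So spent carrier was the resting state, and target formed at the pace of renewal.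

Fresh carrier had two exits, and substrate led impurity by 58.7 to one at the start. At that starting pace the catalyst had a half-life of 0.484 min, shorter than the run of 2.5 min.

Both exits use the same fresh carrier, so its level cancels and a = b^S. I took S = 0.880, the rate constant with substrate over the rate constant with impurity, the selectivity factor. Impurity was charged above the carrier, so b stops at 13.3 %, and the ceiling for target is 83.0 %.

Then the comparison drifted. Salt fell, the back step grew, and a/b rose as b fell, since S is below one. I expected all of these to slow the loss. So I let one rough figure stand for them and reckoned the loss with salt at its level under the ceiling, 58.5 % of its charge. That gave a loss constant of 0.837 min⁻¹, b = 24.0 % at the asked time, and target and crystals at 71.5 %.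

Crystals appear once dissolved target passes 58.0 % of the substrate charge. Target stands on the left of no other step, so Monday's flask stays at 71.5 %. Doubled salt gained 11 percentage points in my reckoning, so I chose Wednesday's.

The forecast gave 73 %, Wednesday's and 73 %, holding that “crystallisation only moves material between target and crystals”.

The flask gave 71.3 %, Wednesday's with a gain of 9.1 points, and 71.3 % after Monday's. At 2.50 min, impurity in the flask stood at 24.2 %, and b^S turns that into 28.7 % of the substrate, where the flask held 28.7 %. In the neighbour flask with 3.3 × 10⁻⁴ M of spent carrier, S puts the ceiling at 19.6 %. That flask reached 18.6 % at 2.50 min, with spent catalyst at 95.0 %.

The numbers of this flask were set for the occasion.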